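The synthesis numbers the heptane chain from the guaiacyl ring (ring A). The syn-3,5-dioxygenated segment C3–C7 is then read as two acetaldehyde units (C4–C5 and C6–C7) strung onto the carbonyl carbon C3 of an arylpropanal. A deoxyribose-phosphate aldolase forges C3–C4 and C5–C6, fixes both carbinol centres and lets the C3 oxygen close on C7 to a six-membered lactol, all in a single aqueous operation. Its precursor is unprotected 3-(4-hydroxy-3-methoxyphenyl)propanal, whose free phenol provides water solubility. The catechol ring (ring B) then enters at C7 as an aryl Grignard reagent. The surplus benzylic oxygen is removed together with the benzyl ethers in the last step.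

Key step: step 2

Assumption: an aldolase variant that tolerates acetaldehyde and has a widened acceptor channel is taken to be accessible by screening. The anomeric centre of the lactols and the benzylic C7 carbinol are carried as epimer mixtures, since both centres disappear later.

Step 1
Reactants: 1 coniferyl aldehyde, (E)-3-(4-hydroxy-3-methoxyphenyl)prop-2-enal
Product: 2 3-(4-hydroxy-3-methoxyphenyl)propanal
Conditions: H2 (1 atm), 5% Pd/C, EtOAc, rt, stopped after one equivalent of H2
Reagents that add atoms: none
Why: Chemoselective heterogeneous hydrogenation: on palladium the conjugated C=C bond of a cinnamaldehyde is saturated far faster than the resulting aliphatic aldehyde is reduced, the aprotic solvent rules out acetal formation, and no stereocentre is created.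

Step 2
Reactants: 2 3-(4-hydroxy-3-methoxyphenyl)propanal; 3 acetaldehyde (two molecules incorporated)
Product: 6 (4R,6R)-6-[2-(4-hydroxy-3-methoxyphenyl)ethyl]oxane-2,4-diol (anomer mixture), via (3R)-hydroxy aldehyde 4 (not isolated), via (3R,5R)-dihydroxy aldehyde 5 (not isolated)
Conditions: 2-deoxyribose-5-phosphate aldolase variant (Cys47 replaced, widened acceptor channel, cell-free extract), 3 (2.3 equiv, slow feed), 0.1 M triethanolamine buffer pH 7.2, DMSO (10% v/v), 25 °C; extraction with EtOAc
Reagents that add atoms: none
Why: Proposed new method: the active-site lysine of this Schiff-base aldolase condenses with 3 to an enamine that attacks the C3 carbonyl of 2, hydrolysis releases 4, and 4 is taken up again as acceptor for a second enamine to give 5. The closest known reaction type is the tandem double acetaldehyde addition of the same enzyme to chloroacetaldehyde and to N-protected 3-aminopropanals, which gives 2,4,6-trideoxyhexose-type lactols; a 3-arylpropanal has not been shown as acceptor, hence the assumed variant. The single ring closes by 6-exo-trig hemiacetalisation of the C3 hydroxyl on the C7 carbonyl, an uncatalysed and thermodynamically favourable event that pulls both reversible aldol equilibria forward. C3 and C5 are each set by the enzyme, which presents the enamine to the same carbonyl face in both rounds, so the acceptor-side carbinol should come out R and the diol syn (4R,6R in ring numbering), a sense that matches the target only when ring A and not ring B sits on the acceptor. The step needs 2 to act as acceptor only, cross-addition to win over self-addition of 3, and a stop after two rounds: the donor pocket holds only two- or three-carbon carbonyl compounds, the slow feed of 3 keeps 2 the dominant acceptor, and lactol formation removes the aldehyde needed for a third round. The unbranched C1–C2 tether holds ring A two carbons away from the reacting carbonyl, and the free phenol keeps 2 dissolved in the buffer.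

Step 3
Reactants: 6 (4R,6R)-6-[2-(4-hydroxy-3-methoxyphenyl)ethyl]oxane-2,4-diol
Product: 7 (4R,6R)-6-{2-[4-(benzyloxy)-3-methoxyphenyl]ethyl}oxane-2,4-diol (anomer mixture)
Conditions: BnBr (1.05 equiv), K2CO3 (1.5 equiv), acetone, rt to 40 °C
Reagents that add atoms: benzyl bromide, BrCc1ccccc1
Why: Williamson ether synthesis: carbonate ionises only the phenol (pKa near 10) and not the lactol or the secondary hydroxyl, so about one equivalent of benzyl bromide should alkylate the phenoxide alone, the weak base leaves the masked β-hydroxy aldehyde intact, and the two ring stereocentres are not involved.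

Step 4
Reactants: 7 (4R,6R)-6-{2-[4-(benzyloxy)-3-methoxyphenyl]ethyl}oxane-2,4-diol; 8 4-bromo-1,2-bis(benzyloxy)benzene
Product: 11 (3R,5R)-1-[3,4-bis(benzyloxy)phenyl]-7-[4-(benzyloxy)-3-methoxyphenyl]heptane-1,3,5-triol (epimer mixture at the benzylic carbinol), via arylmagnesium bromide 9 (not isolated), via ring-opened aldehyde dialkoxide 10 (not isolated)
Conditions: 8 (4.2 equiv), Mg turnings, THF, 45 °C; then 7 in THF, 0 °C to rt; sat. aq. NH4Cl
Reagents that add atoms: magnesium, [Mg] (held only in 9 and 10, lost at work-up)
Why: Grignard addition to a lactol, as practised on 2-deoxy sugar hemiacetals: two equivalents of 9 are spent on the two hydroxyl protons, the anomeric alkoxide opens to aldehyde 10, and a further equivalent adds to C7, giving the new benzylic carbinol without facial control as an epimer mixture that is harmless because this centre is erased in step 6, while C3 and C5 keep their C–O bonds.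

Step 5
Reactants: 11 (3R,5R)-1-[3,4-bis(benzyloxy)phenyl]-7-[4-(benzyloxy)-3-methoxyphenyl]heptane-1,3,5-triol
Product: 12 (3R,5R)-1-[3,4-bis(benzyloxy)phenyl]-7-[4-(benzyloxy)-3-methoxyphenyl]heptane-1,3,5-triyl triacetate (epimer mixture at the benzylic carbon)
Conditions: Ac2O (6 equiv), pyridine, DMAP (cat.), CH2Cl2, 0 °C to rt
Reagents that add atoms: acetic anhydride, CC(=O)OC(C)=O
Why: DMAP-catalysed O-acylation: all three secondary hydroxyls are esterified with retention because no C–O bond is broken, and the basic medium avoids ionisation of the electron-rich benzylic alcohol, which under acid would be trapped by the C3 hydroxyl as a tetrahydropyran.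

Step 6
Reactants: 12 (3R,5R)-1-[3,4-bis(benzyloxy)phenyl]-7-[4-(benzyloxy)-3-methoxyphenyl]heptane-1,3,5-triyl triacetate
Product: 13 (3R,5S)-7-(3,4-dihydroxyphenyl)-1-(4-hydroxy-3-methoxyphenyl)heptane-3,5-diyl diacetate (target, numbered from ring A)
Conditions: H2 (3 bar), 10% Pd/C, EtOAc with 10% AcOH, rt, work-up under argon
Reagents that add atoms: none
Why: Catalytic hydrogenolysis: palladium cleaves only benzylic C–O bonds, that is the three aryl benzyl ethers and the C7 acetate activated by the para oxygen of ring B, whereas the non-benzylic C3 and C5 acetates are inert, so both C7 epimers should converge on the single (3R,5S) diacetate.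

Note on descriptors: the middle carbinol reads R in 5 to 7 and 10 to 12 and S in 13. The only reason is that the oxygenated C7 raises the priority of its branch. The spatial arrangement is unchanged throughout.

Compound list
1 | coniferyl aldehyde, (E)-3-(4-hydroxy-3-methoxyphenyl)prop-2-enal | COc1cc(/C=C/C=O)ccc1O | starting material
2 | 3-(4-hydroxy-3-methoxyphenyl)propanal | COc1cc(CCC=O)ccc1O | intermediate
3 | acetaldehyde | CC=O | starting material
4 | (3R)-3-hydroxy-5-(4-hydroxy-3-methoxyphenyl)pentanal | COc1cc(CC[C@@H](O)CC=O)ccc1O | intermediate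
5 | (3R,5R)-3,5-dihydroxy-7-(4-hydroxy-3-methoxyphenyl)heptanal | COc1cc(CC[C@@H](O)C[C@@H](O)CC=O)ccc1O | intermediate
6 | (4R,6R)-6-[2-(4-hydroxy-3-methoxyphenyl)ethyl]oxane-2,4-diol, anomer mixture | COc1cc(CC[C@@H]2C[C@@H](O)CC(O)O2)ccc1O | intermediate
7 | (4R,6R)-6-{2-[4-(benzyloxy)-3-methoxyphenyl]ethyl}oxane-2,4-diol, anomer mixture | COc1cc(CC[C@@H]2C[C@@H](O)CC(O)O2)ccc1OCc3ccccc3 | intermediate
8 | 4-bromo-1,2-bis(benzyloxy)benzene | Brc1ccc(OCc2ccccc2)c(OCc2ccccc2)c1 | starting material
9 | 3,4-bis(benzyloxy)phenylmagnesium bromide | Br[Mg]c1ccc(OCc2ccccc2)c(OCc2ccccc2)c1 | intermediate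
10 | (3R,5R)-7-[4-(benzyloxy)-3-methoxyphenyl]-3,5-dihydroxyheptanal as its bis(bromomagnesium) alkoxide | COc1cc(CC[C@@H](O[Mg]Br)C[C@@H](O[Mg]Br)CC=O)ccc1OCc2ccccc2 | intermediate
11 | (3R,5R)-1-[3,4-bis(benzyloxy)phenyl]-7-[4-(benzyloxy)-3-methoxyphenyl]heptane-1,3,5-triol, C1 epimers | COc1cc(CC[C@@H](O)C[C@@H](O)CC(O)c2ccc(OCc3ccccc3)c(OCc3ccccc3)c2)ccc1OCc4ccccc4 | intermediate
12 | (3R,5R)-1-[3,4-bis(benzyloxy)phenyl]-7-[4-(benzyloxy)-3-methoxyphenyl]heptane-1,3,5-triyl triacetate, C1 epimers | COc1cc(CC[C@@H](OC(C)=O)C[C@@H](OC(C)=O)CC(OC(C)=O)c2ccc(OCc3ccccc3)c(OCc3ccccc3)c2)ccc1OCc4ccccc4 | intermediate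
13 | (3R,5S)-7-(3,4-dihydroxyphenyl)-1-(4-hydroxy-3-methoxyphenyl)heptane-3,5-diyl diacetate | COc1cc(CC[C@H](C[C@H](CCc2ccc(O)c(O)c2)OC(C)=O)OC(C)=O)ccc1O | target

Total step count: 6
Longest linear sequence: 6 steps (1 to 13). Bromide 8 enters convergently in step 4 without a step of its own.

Steps most likely to fail

1. Step 2 (the labelled step).
- Risk: weak binding or slow turnover of the bulky acceptor could let self-addition of acetaldehyde consume the donor. The sequence could also stall after the first addition, or the enzyme could be inactivated by acetaldehyde before useful conversion.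
- Fallback: known chemistry that sets out from 2 and returns at 7, so step 3 is bypassed. Benzylation of 2 (BnBr, K2CO3, acetone) gives 3-[4-(benzyloxy)-3-methoxyphenyl]propanal F1. A vinylogous Mukaiyama aldol addition of 1-methoxy-1,3-bis(trimethylsilyloxy)buta-1,3-diene follows, catalysed by Ti(OiPr)4 and the BINOL enantiomer that delivers the R carbinol. Desilylation with CF3CO2H should then give methyl (5R)-7-[4-(benzyloxy)-3-methoxyphenyl]-5-hydroxy-3-oxoheptanoate F2. Narasaka–Prasad reduction (Et2BOMe, NaBH4, THF–MeOH, −78 °C) sets the second carbinol syn through the boron chelate, giving methyl (3R,5R)-7-[4-(benzyloxy)-3-methoxyphenyl]-3,5-dihydroxyheptanoate F3. Partial reduction with iBu2AlH (3.5 equiv, CH2Cl2, −78 °C) gives the aldehyde oxidation level, which is trapped by the δ-oxygen and appears after work-up as 7.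

2. Step 4.
- Risk: the magnesium lactolate could open slowly or the polyalkoxide could precipitate. The strongly basic medium could also cause retro-aldol cleavage or β-elimination of the open form before the aryl group adds.
- Fallback: this sets out from 7 and 8 and returns at 11, moving the arylation to a carbonyl group that needs no ring-opening pre-equilibrium. Oxidation of the lactol with Ag2CO3 on Celite (toluene, reflux), which is selective over the secondary alcohol, gives (4R,6R)-6-{2-[4-(benzyloxy)-3-methoxyphenyl]ethyl}-4-hydroxyoxan-2-one F4. Bromine–lithium exchange on 8 (n-BuLi, THF, −78 °C) gives 3,4-bis(benzyloxy)phenyllithium F5. Of 2.2 equivalents, the first is spent on the hydroxyl proton and the second adds once to the lactone at −78 °C, as in aryl C-glycoside chemistry. The product is (4R,6R)-2-[3,4-bis(benzyloxy)phenyl]-6-{2-[4-(benzyloxy)-3-methoxyphenyl]ethyl}oxane-2,4-diol F6. NaBH4 (THF–MeOH, 0 °C) reduces the open hydroxy ketone form of this hemiketal to 11.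

3. Step 6.
- Risk: the C7–O bond could be cleaved incompletely once the fast debenzylation has occurred. The para-hydroxybenzylic acetate could also ionise and eliminate towards C6, which would expose the C5 acetate to allylic hydrogenolysis. A neighbouring-group acetyl shift is a further possibility.
- Fallback: this sets out from 12 and returns at 13, separating the two tasks. Ionic hydrogenation (Et3SiH, BF3·OEt2, CH2Cl2, −78 to −20 °C) replaces the readily ionised benzylic acetate by hydride while the benzyl ethers and the other two acetates remain. The product is (3R,5S)-7-[3,4-bis(benzyloxy)phenyl]-1-[4-(benzyloxy)-3-methoxyphenyl]heptane-3,5-diyl diacetate F7. A plain O-debenzylation (H2, 1 atm, 10% Pd/C, EtOAc, rt) then gives 13.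

Further compounds
F1 | step 2 | 3-[4-(benzyloxy)-3-methoxyphenyl]propanal | COc1cc(CCC=O)ccc1OCc2ccccc2
F2 | step 2 | methyl (5R)-7-[4-(benzyloxy)-3-methoxyphenyl]-5-hydroxy-3-oxoheptanoate | COC(=O)CC(=O)C[C@H](O)CCc1ccc(OCc2ccccc2)c(OC)c1
F3 | step 2 | methyl (3R,5R)-7-[4-(benzyloxy)-3-methoxyphenyl]-3,5-dihydroxyheptanoate | COC(=O)C[C@H](O)C[C@H](O)CCc1ccc(OCc2ccccc2)c(OC)c1
F4 | step 4 | (4R,6R)-6-{2-[4-(benzyloxy)-3-methoxyphenyl]ethyl}-4-hydroxyoxan-2-one | COc1cc(CC[C@@H]2C[C@@H](O)CC(=O)O2)ccc1OCc3ccccc3
F5 | step 4 | 3,4-bis(benzyloxy)phenyllithium | [Li]c1ccc(OCc2ccccc2)c(OCc2ccccc2)c1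
F6 | step 4 | (4R,6R)-2-[3,4-bis(benzyloxy)phenyl]-6-{2-[4-(benzyloxy)-3-methoxyphenyl]ethyl}oxane-2,4-diol | COc1cc(CC[C@@H]2C[C@@H](O)CC(O)(c3ccc(OCc4ccccc4)c(OCc4ccccc4)c3)O2)ccc1OCc5ccccc5
F7 | step 6 | (3R,5S)-7-[3,4-bis(benzyloxy)phenyl]-1-[4-(benzyloxy)-3-methoxyphenyl]heptane-3,5-diyl diacetate | COc1cc(CC[C@@H](OC(C)=O)C[C@@H](OC(C)=O)CCc2ccc(OCc3ccccc3)c(OCc3ccccc3)c2)ccc1OCc4ccccc4
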